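**Retrosynthetic overview**

1. Target (quinone numbering C1=O, C2–OH, C3–OMe, C4=O, C5–hexaprenyl, C6–Me) ⇐ hydrolysis of the C4 vinylogous-ester methoxy group of ortho-quinone 24 and tautomerization ⇐ catechol 23 ⇐ MOM ether 22, a hexasubstituted benzene.
2. Key disconnection of 22 at C1–C2 and C5–C6: the two-carbon unit C1–C6 is lithiated (Z)-1-(methoxymethoxy)propene 18 (an acyl-anion equivalent), the four-carbon unit C2–C3–C4–C5 is cyclobutenone 14.
3. Enabling feature: C2(O)–C3(OMe)–C4(O)–C5 are four contiguous ring carbons with the oxygen pattern of dimethyl squarate (carbonyl, enol ether, enol ether, carbonyl), and C1 and C2 both bear oxygen, so C1 can arrive as an α-alkoxyalkenyl anion; ring strain and the alkoxide then drive 4π opening and 6π closure.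
4. 14 ⇐ dimethyl squarate 11 + hexaprenylbarium chloride 12 (α-selective, E-retentive); hexaprenyl chloride 10 ⇐ two farnesyl units joined by allylic sulfone alkylation.
5. Ring order: the cyclobutene of squarate is a temporary ring; the only ring of the target, the six-membered carbocycle, is formed once, in the key step, by ring expansion.

Key step: step 12

Assumption: all-E hexaprenol is taken as not commercially available and is therefore built from (2E,6E)-farnesol and (2E,6E)-farnesyl bromide.

Notation: "hexaprenyl" means the (2E,6E,10E,14E,18E)-3,7,11,15,19,23-hexamethyltetracosa-2,6,10,14,18,22-hexaen-1-yl group; C1–C6 refer to the quinone numbering given in line 1.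

**Route**

Step 1
Reactants: 1 (2E,6E)-farnesol
Product: 2 (2E,6E)-farnesyl benzyl ether
Conditions: NaH, BnBr, Bu4NI (cat.), THF, 0 °C to rt
Reagents that add atoms: benzyl bromide, BrCc1ccccc1
Why: Williamson ether synthesis on a primary allylic alkoxide should mask the alcohol for the chain extension without touching either E double bond.

Step 2
Reactants: 2 (2E,6E)-farnesyl benzyl ether
Product: 3 (2E,6E,10E)-12-benzyloxy-2,6,10-trimethyldodeca-2,6,10-trien-1-ol
Conditions: SeO2 (cat.), t-BuOOH, salicylic acid (cat.), CH2Cl2, rt
Reagents that add atoms: selenium dioxide (catalytic oxygen carrier), O=[Se]=O; tert-butyl hydroperoxide (terminal oxygen source), CC(C)(C)OO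
Why: Catalytic SeO2 allylic oxidation (ene reaction followed by [2,3]-sigmatropic shift) should hydroxylate the E-methyl group of the terminal, most electron-rich trisubstituted alkene and so set the E geometry of the new allylic alcohol, while the alkene next to the benzyloxy group is deactivated.

Step 3
Reactants: 3 (2E,6E,10E)-12-benzyloxy-2,6,10-trimethyldodeca-2,6,10-trien-1-ol
Product: 4 benzyl (2E,6E,10E)-12-bromo-3,7,11-trimethyldodeca-2,6,10-trien-1-yl ether
Conditions: CBr4, PPh3, CH2Cl2, 0 °C
Reagents that add atoms: tetrabromomethane, BrC(Br)(Br)Br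
Why: The Appel reaction converts the primary allylic alcohol into the bromide by SN2 displacement of the oxyphosphonium group under neutral conditions, which should avoid allylic transposition and E/Z isomerization.

Step 4
Reactants: 5 (2E,6E)-farnesyl bromide
Product: 6 (2E,6E)-farnesyl phenyl sulfone
Conditions: PhSO2Na, DMF, rt
Reagents that add atoms: sodium benzenesulfinate, [Na+].[O-]S(=O)c1ccccc1
Why: S-alkylation of the sulfinate anion by SN2 at the primary allylic bromide should give the allylic sulfone with the double-bond geometry intact.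

Step 5
Reactants: 6 (2E,6E)-farnesyl phenyl sulfone; 4 benzyl (2E,6E,10E)-12-bromo-3,7,11-trimethyldodeca-2,6,10-trien-1-yl ether
Product: 8 all-E hexaprenyl benzyl ether carrying a phenylsulfonyl group at C13, via lithiated sulfone 7 (not isolated)
Conditions: n-BuLi, THF/DMPU, −78 °C; then 4, −78 to −20 °C
Reagents that add atoms: none
Why: Alkylation of an α-sulfonyl allyl carbanion (Julia-type allylic sulfone alkylation) takes place at the sulfone-bearing carbon by SN2 on the allylic bromide, so the head-to-tail C30 skeleton forms with all five trisubstituted E double bonds preserved.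

Step 6
Reactants: 8 all-E hexaprenyl benzyl ether carrying a phenylsulfonyl group at C13
Product: 9 all-E hexaprenol
Conditions: Li, EtNH2, THF, −78 °C; then NH4Cl
Reagents that add atoms: none
Why: Dissolving-metal reduction (Birch-type conditions) cleaves the allylic carbon–sulfur bond and the benzyl ether in one operation, as is usual in polyprenol synthesis, and the low temperature should limit double-bond migration.

Step 7
Reactants: 9 all-E hexaprenol
Product: 10 all-E hexaprenyl chloride
Conditions: NCS, Me2S, CH2Cl2, −40 to 0 °C
Reagents that add atoms: N-chlorosuccinimide, O=C1CCC(=O)N1Cl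
Why: Corey–Kim chlorination converts the allylic alcohol through an alkoxysulfonium ion into the primary chloride by SN2 attack of chloride, without allylic transposition or loss of E geometry.

Step 8
Reactants: 10 all-E hexaprenyl chloride; 11 dimethyl squarate
Product: 13 racemic 4-hydroxy-2,3-dimethoxy-4-hexaprenylcyclobut-2-en-1-one, via hexaprenylbarium chloride 12 (not isolated)
Conditions: Li, biphenyl, BaI2, THF, rt; then 10, −78 °C; then 11, −78 °C; aq. NH4Cl
Reagents that add atoms: none
Why: Allylbarium reagents made from allylic chlorides and activated barium add to ketones through the unsubstituted α-carbon with retention of the E geometry at −78 °C (α-selective allylbarium carbonyl addition), and a squarate carbonyl should take up one organometallic by clean 1,2-addition.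

Step 9
Reactants: 13 racemic 4-hydroxy-2,3-dimethoxy-4-hexaprenylcyclobut-2-en-1-one
Product: 14 racemic 2,3,4-trimethoxy-4-hexaprenylcyclobut-2-en-1-one
Conditions: MeI, Ag2O, MeCN, rt, dark
Reagents that add atoms: iodomethane, CI
Why: Purdie methylation caps the tertiary alcohol under non-basic conditions, which avoids ring opening of the hydroxycyclobutenone and gives a non-migrating leaving group for the later aromatization.

Step 10
Reactants: 15 allyl alcohol
Product: 16 allyl methoxymethyl ether
Conditions: MOMCl, iPr2NEt, CH2Cl2, 0 °C to rt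
Reagents that add atoms: chloromethyl methyl ether, COCCl
Why: O-alkylation of the alcohol with the chloromethyl ether (acetal formation) should proceed cleanly under amine base.

Step 11
Reactants: 16 allyl methoxymethyl ether
Product: 17 (Z)-1-(methoxymethoxy)prop-1-ene
Conditions: t-BuOK (cat.), DMSO, rt
Reagents that add atoms: none
Why: Base-mediated allyl-to-propenyl ether isomerization runs through a potassium-bridged cis allyl anion and should therefore give the (Z)-enol ether.

Step 12
Reactants: 17 (Z)-1-(methoxymethoxy)prop-1-ene; 14 racemic 2,3,4-trimethoxy-4-hexaprenylcyclobut-2-en-1-one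
Product: 22 2,3-dimethoxy-6-(methoxymethoxy)-5-methyl-4-hexaprenylphenol, via alkenyllithium 18 (not isolated), via lithium cyclobutenolate 19 (not isolated), via lithium trienolate 20 (not isolated), via lithium cyclohexadienolate 21 (not isolated)
Conditions: s-BuLi, THF, −78 °C; then 14, −78 °C to rt (45 °C if closure is slow); then 1 M aq. HCl, 0 °C
Reagents that add atoms: none
Why: Proposed new method: the acyl-anion equivalent 18 adds 1,2 to the ketone of 14 and forms the C1–C2 bond between two oxygen-bearing carbons (polarity reversal); the strained lithium cyclobutenolate 19 then opens by oxyanion-accelerated conrotatory 4π cleavage of the bond between the carbinol carbon and the chain-bearing carbon to trienolate 20, which closes by 6π disrotatory electrocyclization (in polar terms a 6-endo conjugate addition of the dienolate γ-carbon to its own α-alkoxy enone) to form the C5–C6 bond in 21, and acid work-up expels methanol from C5 and tautomerizes to the benzene ring of 22. The closest known reaction types are the squarate ester cascade, in which alkoxides of squarate 1,2-bis-adducts open at low temperature and then electrocyclize, and the Moore rearrangement of 4-alkenylcyclobutenones; new here are the 6π closure with a single alkenyl group on a 4-alkyl-4-methoxy mono-adduct and the aromatization by loss of methanol. The six-membered ring is closed by a thermal 6π electrocyclization, so the step is a formal [4+2] union of the four squarate carbons with the two propenyl carbons at the expense of the four-membered ring. The sp3 centres of 19 and 21 are transient and vanish on aromatization, so no stereocontrol is needed and both diastereomers of 19 should converge. The step needs 1,2- rather than 1,4-addition, which organolithium reagents give with squarate mono-adducts at −78 °C, and it needs the alkenyl group to rotate inward, which the outward preference of the alkoxide (the only anionic oxygen, because the neighbouring oxygen is capped as a methyl ether) should secure, while the Z geometry of 17 leaves only hydrogen inward on the propenyl terminus. No ketene is formed, so the polyene chain has no partner for an intramolecular [2+2] reaction and should remain a spectator.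

Step 13
Reactants: 22 2,3-dimethoxy-6-(methoxymethoxy)-5-methyl-4-hexaprenylphenol
Product: 23 3,4-dimethoxy-6-methyl-5-hexaprenylbenzene-1,2-diol
Conditions: p-TsOH·H2O (cat.), MeOH/THF, rt, under argon
Reagents that add atoms: none
Why: Acid-catalysed acetal exchange transfers the methoxymethyl group of the aryl MOM ether to methanol under conditions that trisubstituted polyprenyl alkenes tolerate, and argon protects the electron-rich catechol from air.

Step 14
Reactants: 23 3,4-dimethoxy-6-methyl-5-hexaprenylbenzene-1,2-diol
Product: 25 3-demethylubiquinone-6 (2-hydroxy-3-methoxy-6-methyl-5-hexaprenyl-1,4-benzoquinone), via ortho-quinone 24 (not isolated)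
Conditions: Ag2O, Na2SO4, Et2O, 0 °C, dark; filter; then 0.5 M aq. H2SO4, THF, rt
Reagents that add atoms: water, O
Why: Two-electron oxidation of the catechol gives the 3,4-dimethoxy-ortho-quinone, whose C4 methoxy group is the β-position of a vinylogous ester and should be exchanged for hydroxyl by acid-catalysed conjugate addition–elimination of water, after which tautomerization gives the more stable 2-hydroxy-1,4-benzoquinone with the other methoxy group and the free hydroxyl in the required positions.

**Compound list**

1 | (2E,6E)-farnesol | OC/C=C(\C)CC/C=C(\C)CCC=C(C)C | starting material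
2 | (2E,6E)-farnesyl benzyl ether | c1ccccc1COC/C=C(\C)CC/C=C(\C)CCC=C(C)C | intermediate
3 | (2E,6E,10E)-12-benzyloxy-2,6,10-trimethyldodeca-2,6,10-trien-1-ol | c1ccccc1COC/C=C(\C)CC/C=C(\C)CC/C=C(\C)CO | intermediate
4 | benzyl (2E,6E,10E)-12-bromo-3,7,11-trimethyldodeca-2,6,10-trien-1-yl ether | c1ccccc1COC/C=C(\C)CC/C=C(\C)CC/C=C(\C)CBr | intermediate
5 | (2E,6E)-farnesyl bromide | BrC/C=C(\C)CC/C=C(\C)CCC=C(C)C | starting material
6 | (2E,6E)-farnesyl phenyl sulfone | O=S(=O)(c1ccccc1)C/C=C(\C)CC/C=C(\C)CCC=C(C)C | intermediate
7 | α-lithiated (2E,6E)-farnesyl phenyl sulfone | [Li]C(S(=O)(=O)c1ccccc1)/C=C(\C)CC/C=C(\C)CCC=C(C)C | intermediate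
8 | benzyl ether of all-E 13-(phenylsulfonyl)hexaprenol (racemic at C13) | c1ccccc1COC/C=C(\C)CC/C=C(\C)CC/C=C(\C)CC(S(=O)(=O)c2ccccc2)/C=C(\C)CC/C=C(\C)CCC=C(C)C | intermediate
9 | all-E hexaprenol, (2E,6E,10E,14E,18E)-3,7,11,15,19,23-hexamethyltetracosa-2,6,10,14,18,22-hexaen-1-ol | OC/C=C(\C)CC/C=C(\C)CC/C=C(\C)CC/C=C(\C)CC/C=C(\C)CCC=C(C)C | intermediate
10 | all-E hexaprenyl chloride | ClC/C=C(\C)CC/C=C(\C)CC/C=C(\C)CC/C=C(\C)CC/C=C(\C)CCC=C(C)C | intermediate
11 | dimethyl squarate (3,4-dimethoxycyclobut-3-ene-1,2-dione) | COC1=C(OC)C(=O)C1=O | starting material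
12 | all-E hexaprenylbarium chloride | Cl[Ba]C/C=C(\C)CC/C=C(\C)CC/C=C(\C)CC/C=C(\C)CC/C=C(\C)CCC=C(C)C | intermediate
13 | racemic 4-hydroxy-2,3-dimethoxy-4-hexaprenylcyclobut-2-en-1-one | COC1=C(OC)C(O)(C/C=C(\C)CC/C=C(\C)CC/C=C(\C)CC/C=C(\C)CC/C=C(\C)CCC=C(C)C)C1=O | intermediate
14 | racemic 2,3,4-trimethoxy-4-hexaprenylcyclobut-2-en-1-one | COC1=C(OC)C(OC)(C/C=C(\C)CC/C=C(\C)CC/C=C(\C)CC/C=C(\C)CC/C=C(\C)CCC=C(C)C)C1=O | intermediate
15 | allyl alcohol | OCC=C | starting material
16 | allyl methoxymethyl ether, 3-(methoxymethoxy)prop-1-ene | C=CCOCOC | intermediate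
17 | (Z)-1-(methoxymethoxy)prop-1-ene | C/C=C\OCOC | intermediate
18 | [(Z)-1-(methoxymethoxy)prop-1-en-1-yl]lithium (lithium trans to methyl) | C/C=C(/[Li])OCOC | intermediate
19 | lithium 2,3,4-trimethoxy-1-[(Z)-1-(methoxymethoxy)prop-1-en-1-yl]-4-hexaprenylcyclobut-2-en-1-olate (mixture of diastereomers) | [Li+].[O-]C1(/C(OCOC)=C/C)C(OC)=C(OC)C1(OC)C/C=C(\C)CC/C=C(\C)CC/C=C(\C)CC/C=C(\C)CC/C=C(\C)CCC=C(C)C | intermediate
20 | ring-opened lithium trienolate: MeCH=C(OMOM)–C(OLi)=C(OMe)–C(OMe)=C(OMe)–hexaprenyl, alkenyl group cis to the dienyl chain on the enolate double bond, geometry of the terminal tetrasubstituted double bond not defined | [Li+].C/C=C(OCOC)/C([O-])=C(OC)\C(OC)=C(OC)C/C=C(\C)CC/C=C(\C)CC/C=C(\C)CC/C=C(\C)CC/C=C(\C)CCC=C(C)C | intermediate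
21 | lithium 2,3,4-trimethoxy-6-(methoxymethoxy)-5-methyl-4-hexaprenylcyclohexa-1,5-dien-1-olate (mixture of diastereomers) | [Li+].[O-]C1=C(OCOC)C(C)C(OC)(C/C=C(\C)CC/C=C(\C)CC/C=C(\C)CC/C=C(\C)CC/C=C(\C)CCC=C(C)C)C(OC)=C1OC | intermediate
22 | 2,3-dimethoxy-6-(methoxymethoxy)-5-methyl-4-hexaprenylphenol | Oc1c(OC)c(OC)c(C/C=C(\C)CC/C=C(\C)CC/C=C(\C)CC/C=C(\C)CC/C=C(\C)CCC=C(C)C)c(C)c1OCOC | intermediate
23 | 3,4-dimethoxy-6-methyl-5-hexaprenylbenzene-1,2-diol | Oc1c(OC)c(OC)c(C/C=C(\C)CC/C=C(\C)CC/C=C(\C)CC/C=C(\C)CC/C=C(\C)CCC=C(C)C)c(C)c1O | intermediate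
24 | 3,4-dimethoxy-6-methyl-5-hexaprenylcyclohexa-3,5-diene-1,2-dione | O=C1C(OC)=C(OC)C(C/C=C(\C)CC/C=C(\C)CC/C=C(\C)CC/C=C(\C)CC/C=C(\C)CCC=C(C)C)=C(C)C1=O | intermediate
25 | 3-demethylubiquinone-6, 2-hydroxy-3-methoxy-6-methyl-5-hexaprenyl-1,4-benzoquinone | COC1=C(O)C(=O)C(C)=C(C/C=C(\C)CC/C=C(\C)CC/C=C(\C)CC/C=C(\C)CC/C=C(\C)CCC=C(C)C)C1=O | target

**Step count and risks**

Total step count: 14. Longest linear sequence: 11 steps (steps 1, 2, 3, 5, 6, 7, 8, 9, 12, 13, 14).

Steps most likely to fail:

1. Step 12 (proposed new method). What may go wrong: conjugate instead of 1,2-addition of 18; failure of trienolate 20 to close because a [1,7]-hydrogen shift from an inward chain methylene or protonation to an open-chain divinyl ketone is faster than the 6π closure; loss of the MOM group during the acidic aromatization. Fallback with known chemistry, setting out from hexaprenyl chloride 10 and coming back at catechol 23: the commercial arene 2,3,4-trimethoxy-6-methylbenzaldehyde F1 would be demethylated selectively at the methoxy group ortho to the formyl group with BCl3 (chelation control) to give 2-hydroxy-3,4-dimethoxy-6-methylbenzaldehyde F2. Dakin oxidation (H2O2, NaOH) would give 3,4-dimethoxy-6-methylbenzene-1,2-diol F3, which would be protected with MOMCl and iPr2NEt as 1,2-dimethoxy-3,4-bis(methoxymethoxy)-5-methylbenzene F4 and brominated at its only free ring position with NBS to give 1-bromo-2,3-dimethoxy-4,5-bis(methoxymethoxy)-6-methylbenzene F5. Bromine–lithium exchange (n-BuLi, −78 °C), transmetalation with CuBr·SMe2 and SN2 coupling of the arylcopper reagent with 10 would give the bis-MOM ether of 23 F6, and removal of both MOM groups under the conditions of step 13 would return 23.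

2. Step 8. What may go wrong: attack through the γ-carbon of the allyl metal (giving the tertiary, vinyl-branched adduct), E/Z scrambling of the allylbarium if the temperature rises, or Wurtz homocoupling of 10 during metalation. Fallback, setting out from 10 and coming back at 13: displacement of chloride with PhSNa would give all-E hexaprenyl phenyl sulfide F7; reductive lithiation with lithium 4,4'-di-tert-butylbiphenylide at −78 °C followed by transmetalation with CeCl3 would give an allylcerium reagent, a class that adds to carbonyl groups through the less substituted allyl terminus, and its addition to 11 at −78 °C would give 13.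

3. Step 14. What may go wrong: over-oxidation or decomposition of the electron-rich ortho-quinone before hydrolysis, hydrolysis at the wrong methoxy group, or acid-promoted cyclization of the quinone onto the first double bond of the chain. Fallback, setting out from 22 and coming back at 25: acetylation of the free phenol (Ac2O, pyridine) would give the acetate of 22 F8; oxidative dealkylation of the para-related methoxymethoxy and methoxy groups with (NH4)2Ce(NO3)6 in MeCN/H2O at 0 °C would give the para-quinone directly as 2-acetoxy-3-methoxy-6-methyl-5-hexaprenyl-1,4-benzoquinone F9, with the acetate holding the oxygen differentiation, and mild hydrolysis (aq. NaHCO3, THF, then acidification) would give 25.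

**Further compounds**

F1 | step 12 | 2,3,4-trimethoxy-6-methylbenzaldehyde (commercial starting material of the fallback) | O=Cc1c(C)cc(OC)c(OC)c1OC
F2 | step 12 | 2-hydroxy-3,4-dimethoxy-6-methylbenzaldehyde | O=Cc1c(C)cc(OC)c(OC)c1O
F3 | step 12 | 3,4-dimethoxy-6-methylbenzene-1,2-diol | Oc1c(C)cc(OC)c(OC)c1O
F4 | step 12 | 1,2-dimethoxy-3,4-bis(methoxymethoxy)-5-methylbenzene | COCOc1c(C)cc(OC)c(OC)c1OCOC
F5 | step 12 | 1-bromo-2,3-dimethoxy-4,5-bis(methoxymethoxy)-6-methylbenzene | COCOc1c(C)c(Br)c(OC)c(OC)c1OCOC
F6 | step 12 | bis-MOM ether of 23, 1,2-dimethoxy-3,4-bis(methoxymethoxy)-5-methyl-6-hexaprenylbenzene | COCOc1c(C)c(C/C=C(\C)CC/C=C(\C)CC/C=C(\C)CC/C=C(\C)CC/C=C(\C)CCC=C(C)C)c(OC)c(OC)c1OCOC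
F7 | step 8 | all-E hexaprenyl phenyl sulfide | c1ccccc1SC/C=C(\C)CC/C=C(\C)CC/C=C(\C)CC/C=C(\C)CC/C=C(\C)CCC=C(C)C
F8 | step 14 | acetate of 22, 2,3-dimethoxy-6-(methoxymethoxy)-5-methyl-4-hexaprenylphenyl acetate | CC(=O)Oc1c(OC)c(OC)c(C/C=C(\C)CC/C=C(\C)CC/C=C(\C)CC/C=C(\C)CC/C=C(\C)CCC=C(C)C)c(C)c1OCOC
F9 | step 14 | 2-acetoxy-3-methoxy-6-methyl-5-hexaprenyl-1,4-benzoquinone | COC1=C(OC(C)=O)C(=O)C(C)=C(C/C=C(\C)CC/C=C(\C)CC/C=C(\C)CC/C=C(\C)CC/C=C(\C)CCC=C(C)C)C1=O
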